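(The runs are calculated for an exercise, noise included.)

**Note for the bench.** The capture agent charge was small, 5.00 % of the substrate, and I did not build my reckoning on it. I built it on when the fresh partner's attack on the target stops.

| flask | substrate | fresh partner | coupling partner | capture agent | temperature | remark | time |
|---|---|---|---|---|---|---|---|
| Tuesday's | 0.20 M | 0.26 M | 0.80 M | 0.010 M | 50 °C | run made earlier |  |
| Monday's | 0.20 M | 0.26 M | 0.40 M | 0.010 M | 50 °C | run made earlier |  |
| epsilon | 0.20 M | 0.260 M (in portions, 3, over 2.0 min) | 0.800 M | 0.0100 M | 50 °C | first portion at the start, last at 2.0 min | 5.0 min |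
| beta | 0.20 M | 0.260 M | 0.800 M | 0.0100 M | 50 °C | everything together at the start | 5.0 min |
| eta | 0.20 M (fed, over 2.0 min) | 0.260 M | 0.800 M | 0.0100 M |  | the addition at 30 °C, then warmed to 50 °C; the feed brings no volume worth counting | 5.0 min |
| theta | 0.20 M (fed, over 2.0 min) | 0.260 M | 0.800 M | 0.0100 M | 50 °C | all else is in the flask from the start; the feed brings no volume worth counting | 5.0 min |

Tuesday's run (percent of the substrate charged)

| time / min | over-reaction product / % | target / % |
|---|---|---|
| 0.250 | 0 | 3.4 |
| 0.417 | 1.0 | 9.5 |
| 0.667 | 3.8 | 20.6 |
| 1.00 | 5.1 | 30.6 |
| 2.00 | 4.5 | 54.1 |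
| 3.00 | 3.9 | 66.0 |

Monday's run (percent of the substrate charged)

| time / s | over-reaction product / % | target / % |
|---|---|---|
| 10.0 | 0.3 | 0.8 |
| 20.0 | 0 | 4.2 |
| 30.0 | 2.2 | 3.8 |

(scatter of a reading: 1 percentage point)

- what was read earlier has a scatter of 1 percentage point, one standard deviation
- the earlier runs do not show what temperature does; that part of a forecast is a guess

- the flask that comes out highest in amount of over-reaction product, in percent of the substrate charged, or "all alike" when all lie within 1.5 percentage points (epsilon / beta / eta / theta / all alike)
- over-reaction product at the end, in percent of the substrate charged, epsilon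
- over-reaction product at the end, in percent of the substrate charged, beta
- over-reaction product at the end, in percent of the substrate charged, eta
- over-reaction product at the end, in percent of the substrate charged, theta

Tuesday's run had beta's recipe. Its over-reaction product read 5.1 % at 1.00 min, then 4.5 % and 3.9 %, flat within the scatter, while its target climbed to 66.0 %. So I kept 1.00 min as the closing time: the time after a dose of fresh partner enters at which the over-reaction product stops growing. I treated the fresh partner as pseudo-first-order in coupling partner, so I let this time stretch as the coupling partner charge less the dose, taken as a fraction of that charge, shrinks.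

Beta: closes at 1.00 min, target then reading 30.6 % in Tuesday's run.

Epsilon: last portion at 2.0 min, closes at 3.00 min.

Theta: closes at 1.00 min, with half of the substrate fed.

I therefore expected epsilon above beta, since by my reckoning epsilon closes later than beta, and beta above theta, since at closing theta has half of its substrate fed; eta stayed a guess. What stands at 5.0 min should be final, as that is later than epsilon's closing. Do not add fresh partner late: in epsilon, by my reckoning, the late portion moves the closing time from 1.00 min to 3.00 min.

The forecast differed: all alike, with 4.6 %, 4.6 %, 4.4 % and 4.5 % for epsilon, beta, eta and theta, on the grounds that “each should reach the cap whatever the addition mode”.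

The flasks gave 18.1 % for epsilon, 4.24 % for beta, 1.73 % for eta and 0.521 % for theta, so the highest was epsilon.

substrate + coupling partner → open intermediate (k = 0.0520 M⁻¹ s⁻¹, Ea = 47.0 kJ mol⁻¹); coupling partner + fresh partner → second intermediate (k = 0.140 M⁻¹ s⁻¹, Ea = 51.0 kJ mol⁻¹); open intermediate + second intermediate → target (k = 0.0870 M⁻¹ s⁻¹, Ea = 54.0 kJ mol⁻¹); 2 open intermediate → homo product (k = 0.0210 M⁻¹ s⁻¹, Ea = 48.0 kJ mol⁻¹); open intermediate + capture agent → trapped intermediate (k = 0.0620 M⁻¹ s⁻¹, Ea = 70.0 kJ mol⁻¹); fresh partner + target → over-reaction product (k = 0.360 M⁻¹ s⁻¹, Ea = 49.0 kJ mol⁻¹); (constants at 50 °C) Epsilon still stood at 18.1 % at 50.0 min. The neighbouring flask was theta with 0.65 M of fresh partner. Taking the dose from the coupling partner charge, the remainder as a fraction of that charge fell to 0.188 from 0.675, so I stretched the closing time to 3.60 min, later than the end of the feed at 2.0 min. That flask gave 10.6 % of over-reaction product.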